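**Assumption:** (R)-BINOL/Ti(OiPr)4 is taken to direct the diene to the Re face of each enal carbonyl (giving 2R); if the sense is the opposite, (S)-BINOL is used. The two tropolone tautomers are treated as one compound.

**Retrosynthetic overview**
1. Target ⇐ its bis(O-methyl tropolone) ⇐ the corresponding C4,C4'-diketone (late deoxygenation, then demethylation).
2. Both tropolone rings ⇐ two-fold oxidopyrylium [5+2] cycloaddition/aromatisation on a bis(2,3-dihydro-4H-pyran-4-one) that already carries the diene and all three stereocentres.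
3. The 3-methyl group ⇐ one trans-selective enolate methylation of the C2-symmetric bis(dihydropyranone).
4. Both dihydropyran rings and both C–O stereocentres ⇐ two-directional catalytic asymmetric hetero-Diels–Alder reaction of (E,E)-muconaldehyde with Danishefsky's diene.
5. Ring order: the two pyran rings first (one operation), then the two seven-membered rings (one operation).

Ring A is the methyl-bearing pyran with its tropolone; ring B is the other half. Fused rings are numbered as cyclohepta[b]pyran (O1, C2, C3, C4, C4a, C5–C9, C9a).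

**Step 1**
Reactants: 1 hexa-2,4-diyne-1,6-diol
Product: 2 (2E,4E)-hexa-2,4-diene-1,6-diol
Conditions: LiAlH4 (3 equiv), THF, 0 °C → reflux; H2O/aq NaOH work-up
Reagents that add atoms: none
Why: Alkoxide-directed trans-hydroalumination of both propargylic alcohols (LiAlH4 reduction of propargylic alcohols) gives the E,E-diene.

**Step 2**
Reactants: 2 (2E,4E)-hexa-2,4-diene-1,6-diol
Product: 3 (2E,4E)-hexa-2,4-dienedial
Conditions: MnO2 (20 equiv), CH2Cl2, rt
Reagents that add atoms: none
Why: MnO2 allylic oxidation converts both allylic primary alcohols to aldehydes without touching or isomerising the diene.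

**Step 3**
Reactants: 3 (2E,4E)-hexa-2,4-dienedial; 4 Danishefsky's diene, (E)-1-methoxy-3-(trimethylsilyloxy)buta-1,3-diene (2.6 equiv)
Product: 6 (2R,2'R)-2,2'-[(1E,3E)-buta-1,3-diene-1,4-diyl]bis(2,3-dihydro-4H-pyran-4-one), via bis-silyl aldol adduct 5 (not isolated)
Conditions: (R)-BINOL (20 mol %), Ti(OiPr)4 (10 mol %), 4 Å MS, Et2O, −20 °C; then TFA, CH2Cl2, 0 °C
Reagents that add atoms: none
Why: Keck-type BINOL–titanium-catalysed Mukaiyama aldol/cyclocondensation (formal hetero-Diels–Alder reaction) at both aldehydes forms both pyranone rings, the catalyst directing the diene to the Re face of each formyl group so that C2 and C2' are both R, and the two-fold reaction raises the ee of the C2-symmetric product because the minor sense ends up in a separable meso isomer.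

**Step 4**
Reactants: 6 (2R,2'R)-2,2'-[(1E,3E)-buta-1,3-diene-1,4-diyl]bis(2,3-dihydro-4H-pyran-4-one)
Product: 8 (2S,3S)-3-methyl-2-[(1E,3E)-4-[(2R)-4-oxo-3,4-dihydro-2H-pyran-2-yl]buta-1,3-dien-1-yl]-2,3-dihydro-4H-pyran-4-one, via mono-lithium enolate 7 (not isolated)
Conditions: LiN(iPr)2 (1.0 equiv), THF, −78 °C; MeI (3 equiv), −78 → −40 °C; recovered 6 recycled
Reagents that add atoms: iodomethane, CI
Why: Kinetic enolate alkylation at C3 of one ring, with MeI approaching anti to the C2 dienyl group, sets the 2,3-trans methyl centre (the S descriptors at C2 and C3 reflect changed priorities, not a changed configuration); the two equivalent rings react statistically, so 6 is recycled.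

**Step 5**
Reactants: 9 allomaltol (5-hydroxy-2-methyl-4H-pyran-4-one)
Product: 10 5-hydroxy-4-methoxy-2-methylpyrylium trifluoromethanesulfonate
Conditions: MeOTf (1.1 equiv), CH2Cl2, reflux
Reagents that add atoms: methyl trifluoromethanesulfonate, COS(=O)(=O)C(F)(F)F
Why: O-Methylation of the pyrone carbonyl of a 3-hydroxy-4-pyrone gives the stable hydroxypyrylium salt, the known precursor of the oxidopyrylium ylide.

**Step 6**
Reactants: 8 (2S,3S)-3-methyl-2-[(1E,3E)-4-[(2R)-4-oxo-3,4-dihydro-2H-pyran-2-yl]buta-1,3-dien-1-yl]-2,3-dihydro-4H-pyran-4-one; 10 5-hydroxy-4-methoxy-2-methylpyrylium trifluoromethanesulfonate (5 equiv)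
Product: 13 (2S,3S)-7-methoxy-2-[(1E,3E)-4-[(2R)-7-methoxy-5-methyl-4,8-dioxo-2,3,4,8-tetrahydrocyclohepta[b]pyran-2-yl]buta-1,3-dien-1-yl]-3,5-dimethyl-2,3-dihydrocyclohepta[b]pyran-4,8-dione, via oxidopyrylium ylide 11 (not isolated), via two-fold cycloadduct 12 (not isolated)
Conditions: PhNMe2 (5.5 equiv), CHCl3, 100 °C, sealed tube; then CH2Cl2, Et3N (12 equiv), Me3SiOTf (8 equiv), 0 °C → rt; aq NaHCO3
Reagents that add atoms: none
Why: Proposed new method: a two-fold oxidopyrylium [5+2] cycloaddition of ylide 11 across the C5=C6 bond of each dihydropyranone forms both seven-membered rings in one operation, the vinylogous-ester polarity placing the nucleophilic ylide carbon next to the oxide on the O-bearing C6 and the methyl-bearing terminus on C5 (closest known type: additions of this 3-hydroxy-4-pyrone-derived ylide to acrylates, enones and ynones), after which Me3SiOTf/Et3N soft enolisation of the C4 ketones opens each oxa-bridge by β-elimination and expels the bridging oxygen to give the aromatic methoxytropones (closest known type: Me3SiOTf/Et3N conversion of 8-oxabicyclo[3.2.1]octenones to tropolone ethers), so that every new sp3 centre is erased and C2, C3 and C2' are untouched.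

**Step 7**
Reactants: 13 bis(methoxytropone) diketone
Product: 14 bis-alcohol, (2S,3R)-4-hydroxy-2-[(1E,3E)-4-[(2R)-4-hydroxy-7-methoxy-5-methyl-8-oxo-2,3,4,8-tetrahydrocyclohepta[b]pyran-2-yl]buta-1,3-dien-1-yl]-7-methoxy-3,5-dimethyl-3,4-dihydrocyclohepta[b]pyran-8(2H)-one (C4/C4' epimers)
Conditions: NaBH4 (3 equiv), CeCl3·7H2O (2.2 equiv), MeOH–CH2Cl2, −40 °C
Reagents that add atoms: none
Why: Luche 1,2-reduction takes the two aryl-ketone-like C4 carbonyls while the vinylogous-ester tropone carbonyls are much less electrophilic, and it removes the base-labile flavanone-type ketones at once; the new carbinol centres are deleted in step 9.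

**Step 8**
Reactants: 14 bis-alcohol
Product: 15 bis(O-phenyl thionocarbonate) of 14 (ring A 2S,3S; ring B 2R; C4/C4' epimers)
Conditions: PhOC(S)Cl (3 equiv), pyridine, DMAP (20 mol %), CH2Cl2, rt; aq NaHCO3
Reagents that add atoms: O-phenyl chlorothionoformate, S=C(Cl)Oc1ccccc1
Why: Thioacylation of the two secondary alcohols is the first half of a Barton–McCombie deoxygenation and needs neither acid nor strong base.

**Step 9**
Reactants: 15 bis(O-phenyl thionocarbonate)
Product: 16 (2R,3R)-7-methoxy-2-[(1E,3E)-4-[(2R)-7-methoxy-5-methyl-8-oxo-2,3,4,8-tetrahydrocyclohepta[b]pyran-2-yl]buta-1,3-dien-1-yl]-3,5-dimethyl-3,4-dihydrocyclohepta[b]pyran-8(2H)-one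
Conditions: Bu3SnH (3 equiv), AIBN (20 mol %), toluene, 80 °C
Reagents that add atoms: none
Why: Barton–McCombie radical deoxygenation releases a tropone-stabilised C4 radical that is reduced by Bu3SnH under neutral conditions, avoiding the cationic chemistry that would ionise the dienylic C2–O bonds; no stereocentre is involved.

**Step 10**
Reactants: 16 bis(tropolone methyl ether)
Product: 17 target, (2R,3R)-8-hydroxy-2-[(1E,3E)-4-[(2R)-8-hydroxy-5-methyl-7-oxo-2,3,4,7-tetrahydrocyclohepta[b]pyran-2-yl]buta-1,3-dien-1-yl]-3,5-dimethyl-3,4-dihydrocyclohepta[b]pyran-7(2H)-one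
Conditions: MgI2·OEt2 (6 equiv), toluene, 60 °C; aq NH4Cl
Reagents that add atoms: none
Why: Chelation-assisted ether cleavage, in which MgI2 binds the adjacent tropone C=O/OMe pair and iodide removes the methyl group by SN2, leaves the non-chelating allylic pyran ethers intact and gives the tropolone, whose 7-hydroxy-8-oxo and 8-hydroxy-7-oxo forms are tautomers of the same compound.

**Compound list**
1 | hexa-2,4-diyne-1,6-diol | OCC#CC#CCO | starting material
2 | (2E,4E)-hexa-2,4-diene-1,6-diol | OC/C=C/C=C/CO | intermediate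
3 | (2E,4E)-hexa-2,4-dienedial | O=C/C=C/C=C/C=O | intermediate
4 | Danishefsky's diene, (E)-1-methoxy-3-(trimethylsilyloxy)buta-1,3-diene | CO/C=C/C(=C)O[Si](C)(C)C | starting material
5 | bis-silyl aldol adduct, (1E,5R,6E,8E,10R,13E)-1,14-dimethoxy-5,10-bis(trimethylsilyloxy)tetradeca-1,6,8,13-tetraene-3,12-dione (not isolated) | CO/C=C/C(=O)C[C@@H](O[Si](C)(C)C)/C=C/C=C/[C@H](O[Si](C)(C)C)CC(=O)/C=C/OC | intermediate
6 | (2R,2'R)-2,2'-[(1E,3E)-buta-1,3-diene-1,4-diyl]bis(2,3-dihydro-4H-pyran-4-one) | O=C1C[C@H](/C=C/C=C/[C@H]2CC(=O)C=CO2)OC=C1 | intermediate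
7 | mono-lithium enolate of 6 (C3=C4–OLi in one ring; not isolated) | [Li+].[O-]C1=C[C@H](/C=C/C=C/[C@H]2CC(=O)C=CO2)OC=C1 | intermediate
8 | (2S,3S)-3-methyl-2-[(1E,3E)-4-[(2R)-4-oxo-3,4-dihydro-2H-pyran-2-yl]buta-1,3-dien-1-yl]-2,3-dihydro-4H-pyran-4-one (2,3-trans) | O=C1[C@@H](C)[C@H](/C=C/C=C/[C@H]2CC(=O)C=CO2)OC=C1 | intermediate
9 | allomaltol, 5-hydroxy-2-methyl-4H-pyran-4-one | Cc1cc(=O)c(O)co1 | starting material
10 | 5-hydroxy-4-methoxy-2-methylpyrylium trifluoromethanesulfonate | COc1cc(C)[o+]cc1O.[O-]S(=O)(=O)C(F)(F)F | intermediate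
11 | oxidopyrylium ylide, 4-methoxy-6-methylpyrylium-3-olate (not isolated) | COc1cc(C)[o+]cc1[O-] | intermediate
12 | two-fold [5+2] cycloadduct of 8 with 11: each pyranone C5=C6 bond carries a 3-methoxy-5-methyl-8-oxabicyclo[3.2.1]oct-3-en-2-one bridge; ring A 2S,3S, ring B 2R, new centres as diastereomer mixture (not isolated) | O=C1[C@@H](C)[C@H](/C=C/C=C/[C@H]2CC(=O)C3C(O2)C4OC3(C)C=C(OC)C4=O)OC2C1C1(C)OC2C(=O)C(OC)=C1 | intermediate
13 | (2S,3S)-7-methoxy-2-[(1E,3E)-4-[(2R)-7-methoxy-5-methyl-4,8-dioxo-2,3,4,8-tetrahydrocyclohepta[b]pyran-2-yl]buta-1,3-dien-1-yl]-3,5-dimethyl-2,3-dihydrocyclohepta[b]pyran-4,8-dione | Cc1cc(OC)c(=O)cc2c1C(=O)[C@@H](C)[C@H](/C=C/C=C/[C@H]1CC(=O)c3c(C)cc(OC)c(=O)cc3O1)O2 | intermediate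
14 | bis-alcohol: 13 with both C4 ketones reduced to CH(OH); ring A 2S,3R, ring B 2R, C4/C4' epimers | Cc1cc(OC)c(=O)cc2c1C(O)[C@@H](C)[C@H](/C=C/C=C/[C@H]1CC(O)c3c(C)cc(OC)c(=O)cc3O1)O2 | intermediate
15 | bis(O-phenyl thionocarbonate) of 14; ring A 2S,3S, ring B 2R, C4/C4' epimers | Cc1cc(OC)c(=O)cc2c1C(OC(=S)Oc1ccccc1)[C@@H](C)[C@H](/C=C/C=C/[C@H]1CC(OC(=S)Oc3ccccc3)c3c(C)cc(OC)c(=O)cc3O1)O2 | intermediate
16 | (2R,3R)-7-methoxy-2-[(1E,3E)-4-[(2R)-7-methoxy-5-methyl-8-oxo-2,3,4,8-tetrahydrocyclohepta[b]pyran-2-yl]buta-1,3-dien-1-yl]-3,5-dimethyl-3,4-dihydrocyclohepta[b]pyran-8(2H)-one | Cc1cc(OC)c(=O)cc2c1C[C@@H](C)[C@H](/C=C/C=C/[C@H]1CCc3c(C)cc(OC)c(=O)cc3O1)O2 | intermediate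
17 | (2R,3R)-8-hydroxy-2-[(1E,3E)-4-[(2R)-8-hydroxy-5-methyl-7-oxo-2,3,4,7-tetrahydrocyclohepta[b]pyran-2-yl]buta-1,3-dien-1-yl]-3,5-dimethyl-3,4-dihydrocyclohepta[b]pyran-7(2H)-one | Cc1cc(=O)c(O)cc2c1C[C@@H](C)[C@H](/C=C/C=C/[C@H]1CCc3c(C)cc(=O)c(O)cc3O1)O2 | target

**Total step count:** 10. **Longest linear sequence:** 9 steps (steps 1–4 and 6–10; step 5 is a one-step side branch).

**Three steps most likely to fail**

Step 6. The dihydropyranone alkene is a deactivated (vinylogous-ester) partner, the central diene is a possible competing 2π site, and once the tropones exist the C4 ketones make C2 and C2' flavanone-like (retro-oxa-Michael opening would erode them). The fallback repairs only the third risk, by separating cycloaddition from aromatisation and removing the ketones first; it sets out from 12, isolated after the cycloaddition stage, and comes back at 14. NaBH4 (MeOH–CH2Cl2, −78 °C) reduces the two saturated C4 ketones before any tropone exists, giving the reduced bis-cycloadduct diol F1. Me3SiOTf/Et3N then ionises each bridging ether directly (the tertiary cation is stabilised through the methoxy-enone) and dehydrates to the bis(trimethylsilyl ether) of 14 F2. K2CO3/MeOH frees 14.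

Step 4. The lithium enolate can expel the ring oxygen (β-elimination, loss of C2), and mono-alkylation of two equivalent rings is statistical. The fallback puts the methyl group into the diene instead of using an enolate; it sets out from 3 and 4 and comes back at 8. Dial 3 is treated under the step 3 conditions with a 1:1 mixture of 4 and (1E,3Z)-1-methoxy-3-(trimethylsilyloxy)penta-1,3-diene F3 (from 1-methoxypent-1-en-3-one, Me3SiOTf, Et3N). The mixed bis-silyl aldol adduct F4 is cyclised with TFA, which also equilibrates C3 to the 2,3-trans isomer, and 8 is isolated by chromatography. The statistical ceiling remains, but no enolate is formed.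

Step 9. Stannyl radicals may add to the tropone carbonyls or the diene, and the C4 positions are hindered by the neighbouring ring methyl groups. The fallback replaces thiocarbonyl radical chemistry by electron transfer through the tropone; it sets out from 14 and comes back at 16. Ac2O/pyridine/DMAP gives the bis-acetate of 14 F5, and SmI2 (THF–MeOH, −78 °C) reduces each tropone to its radical anion, which expels the vinylogously α-placed acetate; protonation at C4 gives 16.

**Further compounds**
F1 | step 6 | reduced bis-cycloadduct diol (12 with both C4 ketones as CH(OH); ring A 2S,3R, ring B 2R) | OC1[C@@H](C)[C@H](/C=C/C=C/[C@H]2CC(O)C3C(O2)C4OC3(C)C=C(OC)C4=O)OC2C1C1(C)OC2C(=O)C(OC)=C1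
F2 | step 6 | bis(trimethylsilyl ether) of 14 | Cc1cc(OC)c(=O)cc2c1C(O[Si](C)(C)C)[C@@H](C)[C@H](/C=C/C=C/[C@H]1CC(O[Si](C)(C)C)c3c(C)cc(OC)c(=O)cc3O1)O2
F3 | step 4 | (1E,3Z)-1-methoxy-3-(trimethylsilyloxy)penta-1,3-diene | CO/C=C/C(O[Si](C)(C)C)=C/C
F4 | step 4 | mixed bis-silyl aldol adduct (5 with one methyl group at C4; carbinol configuration as in 5, methyl epimers) | CO/C=C/C(=O)C(C)[C@@H](O[Si](C)(C)C)/C=C/C=C/[C@H](O[Si](C)(C)C)CC(=O)/C=C/OC
F5 | step 9 | bis-acetate of 14 | Cc1cc(OC)c(=O)cc2c1C(OC(C)=O)[C@@H](C)[C@H](/C=C/C=C/[C@H]1CC(OC(C)=O)c3c(C)cc(OC)c(=O)cc3O1)O2
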